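Early times opened the meeting. The analyst pointed out that in Wednesday's run L stood at 0.2 % after 2.00 min and at 3.5 % after 6.00 min, and she argued that such a lag shows L comes through Q, not straight from Z.

| flask | Z | E | J | remark | time |
|---|---|---|---|---|---|
| Wednesday's | 0.25 M | 0.58 equiv | 2 equiv | run made earlier |  |
| Monday's | 0.25 M | 1.6 equiv | 2 equiv | run made earlier |  |
| Sunday's | 0.25 M | 1.2 equiv | 1.8 equiv | run made earlier |  |
| alder | 0.25 M | 0.400 equiv | 1.00 equiv |  | 2.0 h |
| oak | 0.25 M | 1.20 equiv | 2.00 equiv |  | 1.0 h |

| run | time / min | L / % |
|---|---|---|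
| Wednesday's | 2.00 | 0.2 |
| Wednesday's | 6.00 | 3.5 |
| Wednesday's | 10.0 | 7.9 |
| Wednesday's | 15.0 | 13.9 |
| Wednesday's | 25.0 | 25.8 |
| Wednesday's | 30.0 | 29.8 |
| Monday's | 2.00 | 1.1 |
| Monday's | 6.00 | 9.6 |
| Monday's | 10.0 | 18.5 |
| Monday's | 15.0 | 31.2 |
| Monday's | 25.0 | 50.3 |
| Monday's | 30.0 | 58.5 |
| Sunday's | 6.00 | 6.5 |
| Sunday's | 12.0 | 17.5 |
| Sunday's | 20.0 | 32.4 |
| Sunday's | 25.0 | 41.1 |
| Sunday's | 30.0 | 47.7 |

(scatter of a reading: 0.3 percentage points)

- reactions considered so far: Z + E -> Q; J + Q -> L; Z + J -> X

1. the winner by amount of L, in percent of the Z charged; "neither" if no more than 2 percentage points parts them (alder / oak / neither)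
2. how much L is there at the end, in percent of the Z charged: alder
3. how much L is there at the end, in percent of the Z charged: oak

The chair asked where each flask must end. The analyst answered that each L takes up one Z and one E, and she proposed the ceiling, the L a charge allows in percent of the Z charged, which is the smaller of the E and Z charged, with J at 1.00 equiv or above in both flasks. For alder she put it at 40.0 %, E being the limiting reagent; for oak, with 1.20 equiv of E, she put it at 100 %.

The chair then asked how fast the ceiling is approached. The analyst took Sunday's run, which has oak's E and 1.8 equiv of J. Over its last two readings L gained 6.6 percentage points in 5.00 min, with a mean gap to the ceiling of 56 points, so the gap was closing at 0.0237 /min. She assumed that this closing rate stays the same in oak up to its 1.0 h and reckoned 74.3 %. For alder she committed to a figure under 40.0 %, since Q must still pass on. Her oak figure exceeds alder's ceiling, so she named oak.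

The forecaster, reading “the simple chain with a slow second step”, gave oak as winner, with alder at 33 % and oak at 68 %. The analyst's oak figure stands above that.

    Z + E → Q (k = 0.323 /M/min)
    J + Q → L (k = 0.128 /M/min)
    Z + J → X (k = 0.00198 /M/min)

The flask gave oak as the winner, with oak at 76.3 %, 8.3 points above the forecast, and alder at 35.9 %, under its ceiling of 40.0 %. Alder was held down because its E was consumed: with E kept at its charge, the same flask gives 70.6 %, while left until 20.0 h it reaches 40.0 %, the ceiling. A neighbour of alder charged with 1.00 equiv of E, and so with a ceiling of 100 %, gives 69.3 % at 2.00 h.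

The earlier runs and the new flask were computed on assumed constants, noise included.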